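## Retrosynthetic overview

1. Target 16 is 3-docosyl-5-methoxy-2-methylcyclohexa-2,5-diene-1,4-dione (C30H52O3, one ring, no stereocentre). Its ring is opened at the bond between carbonyl carbon C1 and the methyl-bearing carbon C2; in the forward sense this bond is made by six-electron electrocyclisation of a dienylketene, which closes the only ring.
2. Enabling feature: the ring oxygens are para (C1, C4), a methoxy group sits on C5 beside C4 and a hydrogen on C6 beside C1. The atoms C1–C6–C5–C4 are therefore the four-membered ring of 3-methoxycyclobut-3-ene-1,2-dione 10, C2(CH3)=C3(C22H45) is a plain alkene that can arrive as an alkenyl anion, and C1 becomes a ketene carbon when the four-membered ring opens.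
3. Halves: alkenyl iodide 7 (iodo-Wittig olefination of acetaldehyde 3 with the ylide from 1-bromodocosane 1) and semisquarate 10 (hydride reduction and acid transposition of dimethyl squarate 8).
4. Ring order: the cyclobutene ring is bought in 8; the six-membered ring is formed last, in step 5, where 7 and 10 are joined, ring-expanded and oxidised in one telescoped operation.

Key step: step 5

Remark: the side chain is read as unbranched docosyl (22 carbons); the alkene geometry of 7 and the racemic centres of 9, 12 and 14 are erased before the target is reached.

## Route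

Step 1
Reactants: 1 1-bromodocosane
Product: 2 docosyl(triphenyl)phosphonium bromide
Conditions: PPh3 (1.1 equiv), MeCN/PhMe, reflux
Reagents that add atoms: triphenylphosphine, c1ccc(cc1)P(c1ccccc1)c1ccccc1
Why: SN2 alkylation of triphenylphosphine by an unhindered primary bromide is a routine phosphonium salt formation.

Step 2
Reactants: 2 docosyl(triphenyl)phosphonium bromide; 3 acetaldehyde
Product: 7 (2Z)-3-iodopentacos-2-ene, via phosphorus ylide 4 (not isolated), via iodophosphonium iodide 5 (not isolated), via iodo ylide 6 (not isolated)
Conditions: n-BuLi, THF, 0 °C; add to I2, THF, −78 °C; NaN(SiMe3)2, −20 °C; 3, −78 °C to rt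
Reagents that add atoms: iodine, [I][I]
Why: Iodo-Wittig (Stork–Zhao-type) olefination, in which the ylide is iodinated, the α-iodophosphonium salt is deprotonated and the α-iodo ylide condenses with the unhindered aldehyde, should give the trisubstituted iodoalkene with iodine cis to the methyl group under kinetic Wittig control.

Step 3
Reactants: 8 dimethyl squarate (3,4-dimethoxycyclobut-3-ene-1,2-dione)
Product: 9 4-hydroxy-2,3-dimethoxycyclobut-2-en-1-one (racemic)
Conditions: LiAlH(OtBu)3 (1.05 equiv), THF, −78 to −20 °C; aq. potassium sodium tartrate work-up
Reagents that add atoms: none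
Why: The bulky, mild hydride should reduce one of the two equivalent carbonyl groups by 1,2-addition and stop at the hydroxycyclobutenone (known reduction of dialkyl squarates); the new centre is racemic and is destroyed in step 4.

Step 4
Reactants: 9 4-hydroxy-2,3-dimethoxycyclobut-2-en-1-one
Product: 10 3-methoxycyclobut-3-ene-1,2-dione
Conditions: conc. HCl (cat.), CH2Cl2, rt
Reagents that add atoms: water, O
Why: Acid-mediated 1,3-transposition of a 4-hydroxycyclobutenone (the allylic hydroxyl ionises, water returns at the methoxy-bearing C2, methanol is lost) is the standard entry from squarate adducts to cyclobutenediones, here with hydrogen as the group at C4.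

Step 5
Reactants: 7 (2Z)-3-iodopentacos-2-ene; 10 3-methoxycyclobut-3-ene-1,2-dione
Product: 16 3-docosyl-5-methoxy-2-methylcyclohexa-2,5-diene-1,4-dione (target), via alkenyllithium 11 (not isolated), via hydroxycyclobutenone 12 (not isolated), via dienylketene 13 (not isolated), via cyclohexadienone 14 (not isolated), via hydroquinone 15 (not isolated)
Conditions: t-BuLi (2 equiv), Et2O, −78 °C; cannulate into 10 (1.2 equiv), THF, −78 °C; aq. NH4Cl; then p-xylene, 138 °C, Ar; then Ag2O, Na2SO4, rt
Reagents that add atoms: none
Why: Iodine–lithium exchange with retention gives 11, which should add 1,2 to the carbonyl of 10 that is attached to the methoxy-bearing carbon, because the other carbonyl is the deactivated carbonyl of a vinylogous ester; this places the methoxy group beside the carbonyl that will neighbour the docosyl-bearing carbon. On heating, adduct 12 should undergo conrotatory four-electron ring opening with the hydroxyl turning outward (torquoselectivity of a donor substituent), which puts the alkenyl group cis to the ketene in 13. Thermal disrotatory six-electron electrocyclisation of 13 then closes the six-membered ring by joining the ketene carbon to the methyl-bearing alkene terminus, enolisation of 14 gives hydroquinone 15, and Ag2O oxidises 15 to the quinone. The closest known reaction type is the Moore rearrangement of 4-alkenyl-4-hydroxycyclobutenones to hydroquinones, known for propen-2-yl and cycloalkenyl groups, from which the present alkenyl group differs in chain length and in the inward-pointing methyl group on the alkene terminus. No stereocentre remains, since the carbinol centre of 12 and the sp3 centre of 14 are erased on aromatisation and the alkene geometry of 7 does not reach the product. The selectivities needed are the site of carbonyl attack and the outward rotation of the hydroxyl, secured by the vinylogous ester in 10 and by the oxygen donor on C4 of 12.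

## Compound list

1 | 1-bromodocosane | CCCCCCCCCCCCCCCCCCCCCCBr | starting material
2 | docosyl(triphenyl)phosphonium bromide | CCCCCCCCCCCCCCCCCCCCCC[P+](c1ccccc1)(c1ccccc1)c1ccccc1.[Br-] | intermediate
3 | acetaldehyde | CC=O | starting material
4 | docosylidene(triphenyl)phosphorane | CCCCCCCCCCCCCCCCCCCCCC=P(c1ccccc1)(c1ccccc1)c1ccccc1 | intermediate
5 | (1-iododocosyl)(triphenyl)phosphonium iodide (racemic) | CCCCCCCCCCCCCCCCCCCCCC(I)[P+](c1ccccc1)(c1ccccc1)c1ccccc1.[I-] | intermediate
6 | (1-iododocosylidene)(triphenyl)phosphorane | CCCCCCCCCCCCCCCCCCCCCC(I)=P(c1ccccc1)(c1ccccc1)c1ccccc1 | intermediate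
7 | (2Z)-3-iodopentacos-2-ene | C/C=C(\I)CCCCCCCCCCCCCCCCCCCCCC | intermediate
8 | dimethyl squarate (3,4-dimethoxycyclobut-3-ene-1,2-dione) | COC1=C(OC)C(=O)C1=O | starting material
9 | 4-hydroxy-2,3-dimethoxycyclobut-2-en-1-one (racemic) | COC1=C(OC)C(O)C1=O | intermediate
10 | 3-methoxycyclobut-3-ene-1,2-dione | COC1=CC(=O)C1=O | intermediate
11 | (2E)-pentacos-2-en-3-yllithium (lithium cis to the C1 methyl) | C/C=C(\[Li])CCCCCCCCCCCCCCCCCCCCCC | intermediate
12 | 4-hydroxy-3-methoxy-4-[(2Z)-pentacos-2-en-3-yl]cyclobut-2-en-1-one (racemic) | C/C=C(\C1(O)C(OC)=CC1=O)CCCCCCCCCCCCCCCCCCCCCC | intermediate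
13 | 5-docosyl-4-hydroxy-3-methoxyhepta-1,3,5-trien-1-one (dienylketene; alkenyl cis to the ketene, methyl inward) | O=C=C/C(OC)=C(/O)\C(CCCCCCCCCCCCCCCCCCCCCC)=C/C | intermediate
14 | 5-docosyl-4-hydroxy-3-methoxy-6-methylcyclohexa-2,4-dien-1-one (racemic) | CC1C(=O)C=C(OC)C(O)=C1CCCCCCCCCCCCCCCCCCCCCC | intermediate
15 | 3-docosyl-5-methoxy-2-methylbenzene-1,4-diol | CCCCCCCCCCCCCCCCCCCCCCc1c(C)c(O)cc(OC)c1O | intermediate
16 | 3-docosyl-5-methoxy-2-methylcyclohexa-2,5-diene-1,4-dione | CCCCCCCCCCCCCCCCCCCCCCC1=C(C)C(=O)C=C(OC)C1=O | target

## Step count and risks

Total step count: 5. Longest linear sequence: 3 steps (steps 1, 2 and 5, or steps 3, 4 and 5).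

Steps most likely to fail:

1. Step 5 (key step). The alkenyllithium may attack the vinylogous-ester carbonyl or add in conjugate fashion to the unsubstituted ring carbon of 10. If the six-electron closure is slowed by the methyl group that points inward in 13, reversible ring opening may also drain material through intramolecular capture of the ketene by the hydroxyl (furanone formation). The fallback sets out from 7 and returns at 16, and replaces the hydroxycyclobutenone by a benzannulation that has no hydroxyl on the ketene precursor and no carbonyl addition. Alkenyllithium 11, made from 7 as above, would be acylated with N-methoxy-N-methylacetamide to give (3Z)-3-docosylpent-3-en-2-one F1. Its kinetic lithium enolate (LiN(SiMe3)2, THF, −78 °C) would be trifluoroacetylated with CF3CO2CH2CF3 to give (5Z)-5-docosyl-1,1,1-trifluorohept-5-ene-2,4-dione F2. Detrifluoroacetylative diazo transfer (MsN3, Et3N, H2O, MeCN) should then give (3Z)-1-diazo-3-docosylpent-3-en-2-one F3. Irradiation of F3 with methoxyacetylene in 1,2-dichloroethane and subsequent heating (photochemical Danheiser benzannulation: Wolff rearrangement, [2+2] cycloaddition, four-electron opening, six-electron closure at the same ketene-carbon-to-alkene-terminus bond) should give 3-docosyl-5-methoxy-2-methylphenol F4. Oxidation of F4 at its free para position with (KSO3)2NO (Fremy's salt) in buffered acetone/water would give 16.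

2. Step 2. Halogen exchange between ylide 4 and salt 5, or incomplete iodination, may lower conversion and leave iodine-free alkene that is hard to separate from 7. The fallback sets out from 1 and returns at 11, and replaces the olefination by a cross-coupling. Zinc insertion into 1 (Zn dust activated with I2, N,N-dimethylacetamide, 80 °C) would give docosylzinc bromide F5. Negishi coupling of F5 with commercial 1,1-dichloroprop-1-ene under PdCl2(DPEphos) catalysis, which substitutes the chlorine trans to the methyl group, should give (2Z)-3-chloropentacos-2-ene F6. Reductive lithiation of F6 (Li powder, catalytic 4,4'-di-tert-butylbiphenyl, THF, −78 °C) would give 11, possibly together with its geometric isomer, which converges on the same hydroquinone 15.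

3. Step 4. Hydrolysis of the vinylogous ester may run past the transposition, and the small, water-soluble dione may be lost on isolation. The fallback sets out from 9 and returns at 10, and drives the hydrolysis to completion on purpose. Warming 9 in aqueous HCl would give 3-hydroxycyclobut-3-ene-1,2-dione (semisquaric acid) F7, isolated by evaporation and crystallisation. O-Methylation of F7 with HC(OMe)3 in MeOH at reflux, the method used to esterify squaric acid, would then give 10.

## Further compounds

F1 | step 5 | (3Z)-3-docosylpent-3-en-2-one | C/C=C(\C(C)=O)CCCCCCCCCCCCCCCCCCCCCC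
F2 | step 5 | (5Z)-5-docosyl-1,1,1-trifluorohept-5-ene-2,4-dione | C/C=C(\C(=O)CC(=O)C(F)(F)F)CCCCCCCCCCCCCCCCCCCCCC
F3 | step 5 | (3Z)-1-diazo-3-docosylpent-3-en-2-one | C/C=C(\C(=O)C=[N+]=[N-])CCCCCCCCCCCCCCCCCCCCCC
F4 | step 5 | 3-docosyl-5-methoxy-2-methylphenol | CCCCCCCCCCCCCCCCCCCCCCc1cc(OC)cc(O)c1C
F5 | step 2 | docosylzinc bromide | CCCCCCCCCCCCCCCCCCCCCC[Zn]Br
F6 | step 2 | (2Z)-3-chloropentacos-2-ene | C/C=C(\Cl)CCCCCCCCCCCCCCCCCCCCCC
F7 | step 4 | 3-hydroxycyclobut-3-ene-1,2-dione (semisquaric acid) | OC1=CC(=O)C1=O
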